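**Plan**
1. Retrosynthesis: the prenyl group is traced back to an allyl group (alkene exchange), the acetyl group is cut from C5', and the benzene ring is opened at C2'–C3' and C4'–C5' (C1'–C2' breaks and re-forms in the same operation). This leaves a 4-(pyranylmethyl)-3-alkoxycyclobutenone and an allyl-bearing siloxyalkyne.
2. Enabling feature: in the benzene ring the oxygen-bearing C2', C4' and C6' alternate with the carbon-bearing C1' (CH2 bridge), C3' (prenyl) and C5' (acetyl). This is the pattern left when three O–C–C units, a ketene (C2'–C1'), an alkynyl ether (C6'–C5') and a siloxyalkyne (C4'–C3'), are joined head to tail.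
3. Forward: the pyranone ring is made first (3-pentanone enol ether plus malonyl dichloride), allylated at C3, O-protected, and its side chain oxidised to the propanoic acid. The derived ketene and an alkynyl ether give the four-membered ring, and heating with the siloxyalkyne builds the benzene ring.
4. End game: fluoride deprotection, C-acetylation at the one free ring carbon C5', and cross-metathesis of allyl to prenyl.
5. Protecting-group logic: the cyclobutenone oxygen is the 2-(trimethylsilyl)ethyl ether installed directly by the ketene cycloaddition, so no enolisable 1,3-dione intervenes and the regiochemistry is fixed. The C3' chain stays allyl until the end so that the Lewis-acid acetylation never meets an ortho-prenylphenol.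
6. Stereochemistry: arzanol has no stereocentre and no E/Z alkene; the only stereocentre on the way (C4 of the cyclobutenone, racemic) vanishes on aromatisation.

Key step: step 10

Remark on the chemistry: pent-1-en-4-yne, 2-(trimethylsilyl)ethanol and trichloroethylene are taken as purchasable. In names, Pyr is the 6-ethyl-5-methyl-2-oxo-4-[2-(trimethylsilyl)ethoxy]-2H-pyran-3-yl group, and primed locants number the benzene ring from C1', the carbon carrying the CH2 bridge.

**Route**

Step 1
Reactants: 1 pentan-3-one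
Product: 2 (Z)-trimethyl(pent-2-en-3-yloxy)silane
Conditions: TMSOTf, Et3N, Et2O, 0 °C
Reagents that add atoms: trimethylsilyl trifluoromethanesulfonate, C[Si](C)(C)OS(=O)(=O)C(F)(F)F
Why: Soft enolisation (silyl enol ether formation with a silyl triflate and an amine) of a symmetrical ketone can give only one regioisomer, expected mainly Z, and the geometry has no bearing on step 2.

Step 2
Reactants: 2 (Z)-trimethyl(pent-2-en-3-yloxy)silane; 3 malonyl dichloride
Product: 4 6-ethyl-4-hydroxy-5-methyl-2H-pyran-2-one
Conditions: Et2O, −78 °C to rt; product filtered off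
Reagents that add atoms: none
Why: C-acylation of the silyl enol ether by one acid chloride group followed by O-acylative ring closure on the second (pyranone synthesis from enol ethers and malonyl dichloride) places ethyl at C6 and methyl at C5 of the 4-hydroxy-2-pyranone.

Step 3
Reactants: 4 6-ethyl-4-hydroxy-5-methyl-2H-pyran-2-one; 5 allyl methyl carbonate
Product: 6 6-ethyl-4-hydroxy-5-methyl-3-(prop-2-en-1-yl)-2H-pyran-2-one
Conditions: Pd(PPh3)4 (2 mol %), THF, 40 °C
Reagents that add atoms: none
Why: In this Tsuji–Trost allylation the methoxide released from the carbonate deprotonates the acidic pyranone, which attacks the allylpalladium electrophile at C3, its only nucleophilic carbon, while any O-allyl ether is re-ionised by the zerovalent palladium catalyst and funnelled to the C-allyl product.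

Step 4
Reactants: 6 6-ethyl-4-hydroxy-5-methyl-3-(prop-2-en-1-yl)-2H-pyran-2-one; 7 2-(trimethylsilyl)ethanol
Product: 8 6-ethyl-5-methyl-3-(prop-2-en-1-yl)-4-[2-(trimethylsilyl)ethoxy]-2H-pyran-2-one
Conditions: PPh3, DIAD, THF, 0 °C to rt
Reagents that add atoms: none
Why: Mitsunobu etherification alkylates the acidic vinylogous-acid OH on the C4 oxygen, as with other 4-hydroxy-2-pyranones, and the resulting silylethyl vinylogous ester should withstand borane, oxidant, acid chloride, amine and heat yet fall to fluoride.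

Step 5
Reactants: 8 6-ethyl-5-methyl-3-(prop-2-en-1-yl)-4-[2-(trimethylsilyl)ethoxy]-2H-pyran-2-one
Product: 10 6-ethyl-3-(3-hydroxypropyl)-5-methyl-4-[2-(trimethylsilyl)ethoxy]-2H-pyran-2-one, via B-alkyl-9-BBN adduct 9 (not isolated)
Conditions: 9-BBN, THF, 0 °C to rt; then NaBO3·4H2O, H2O, rt
Reagents that add atoms: sodium perborate, [Na+].[Na+].O[B-]1(O)OO[B-](O)(O)OO1
Why: Brown hydroboration–oxidation with 9-BBN adds anti-Markovnikov to the monosubstituted alkene only, the tetrasubstituted ring double bonds and the lactone being inert, and perborate oxidises the C–B bond without the strong alkali that could open the pyranone.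

Step 6
Reactants: 10 6-ethyl-3-(3-hydroxypropyl)-5-methyl-4-[2-(trimethylsilyl)ethoxy]-2H-pyran-2-one
Product: 12 3-Pyr-propanoic acid, via aldehyde 11 (not isolated)
Conditions: TEMPO (20 mol %), PhI(OAc)2 (2.5 equiv), MeCN–H2O, rt
Reagents that add atoms: water, O
Why: Oxoammonium (TEMPO/PhI(OAc)2) oxidation in aqueous acetonitrile takes a primary alcohol through the aldehyde hydrate to the acid under near-neutral conditions that should leave the silylethyl ether and the pyranone untouched.

Step 7
Reactants: 7 2-(trimethylsilyl)ethanol; 13 trichloroethylene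
Product: 17 [2-(ethynyloxy)ethyl]trimethylsilane, via potassium alkoxide 14 (not isolated), via dichlorovinyl ether 15 (not isolated), via lithium alkoxyacetylide 16 (not isolated)
Conditions: KH, THF, 0 °C; Cl2C=CHCl, −50 °C to rt; n-BuLi (2.3 equiv), −70 to −40 °C; H2O, −70 °C to rt
Reagents that add atoms: none
Why: This is the standard alkoxide/trichloroethylene route to alkynyl ethers, in which the alkoxide gives the (E)-1,2-dichlorovinyl ether by addition–elimination and n-BuLi then effects elimination and chlorine–lithium exchange to the alkoxyacetylide, which is protonated.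

Step 8
Reactants: 12 3-Pyr-propanoic acid; 17 [2-(ethynyloxy)ethyl]trimethylsilane
Product: 20 racemic 4-(Pyr-methyl)-3-[2-(trimethylsilyl)ethoxy]cyclobut-2-en-1-one, via acid chloride 18 (not isolated), via ketene 19 (not isolated)
Conditions: Me2C=C(Cl)NMe2, CH2Cl2, 0 °C to rt; then slow addition to 17 (2.5 equiv), Et3N, CH2Cl2, rt
Reagents that add atoms: none
Why: Dehydrochlorination gives the aldoketene, which undergoes the known ketene–alkynyl ether (2+2) cycloaddition with the unsubstituted alkyne carbon bonding to the ketene carbonyl carbon, so the alkoxy group must sit at C3 and the pyranylmethyl arm at C4 (new stereocentre, racemic, erased in step 10).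

Step 9
Reactants: 21 pent-1-en-4-yne
Product: 24 triisopropyl(pent-4-en-1-yn-1-yloxy)silane, via lithium acetylide 22 (not isolated), via lithium ynolate 23 (not isolated)
Conditions: n-BuLi, THF, −78 °C; LiOOt-Bu (from t-BuOOH and LiN(SiMe3)2), −78 to 0 °C; TIPSOTf, −78 to 0 °C
Reagents that add atoms: tert-butyl hydroperoxide, CC(C)(C)OO; triisopropylsilyl trifluoromethanesulfonate, CC(C)[Si](C(C)C)(C(C)C)OS(=O)(=O)C(F)(F)F
Why: Oxidation of a lithium acetylide with lithium tert-butyl peroxide gives the ynolate, and the bulky silyl triflate silylates it on oxygen to an isolable triisopropylsilyl ynol ether (ynolate O-silylation).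

Step 10
Reactants: 20 racemic 4-(Pyr-methyl)-3-[2-(trimethylsilyl)ethoxy]cyclobut-2-en-1-one; 24 triisopropyl(pent-4-en-1-yn-1-yloxy)silane
Product: 29 3-{[2-hydroxy-3-(prop-2-en-1-yl)-4-(triisopropylsilyloxy)-6-[2-(trimethylsilyl)ethoxy]phenyl]methyl}-6-ethyl-5-methyl-4-[2-(trimethylsilyl)ethoxy]-2H-pyran-2-one, via vinylketene 25 (not isolated), via vinylcyclobutenone 26 (not isolated), via dienylketene 27 (not isolated), via cyclohexadienone 28 (not isolated)
Conditions: 24 (2 equiv), toluene, 80 °C then 110 °C, sealed tube, argon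
Reagents that add atoms: none
Why: Proposed new method: on heating, 20 should open by 4π-electrocyclic cleavage of its C1–C4 bond to the 3-alkoxyvinylketene 25 (pyranylmethyl group rotating outward); ynol ether 24 then adds across the ketene C=C in a (2+2) cycloaddition, its allyl-bearing carbon bonding to the ketene carbonyl carbon (C2'–C3') and its oxygen-bearing carbon to the ketene α-carbon (C4'–C5'), the 2-vinylcyclobutenone 26 opens (4π) to dienylketene 27, and 27 closes (6π) to cyclohexadienone 28, which enolises to phenol 29. The closest known reaction type is the Danheiser benzannulation, in which 3-alkyl- or 3-arylcyclobutenones and alkoxy- or siloxyalkynes give resorcinol monoethers by this same cascade; new here is a cyclobutenone already carrying an alkoxy group at C3 (a vinylogous ester), so that a third oxygen enters the ring and a phloroglucinol results. The one ring formed, the benzene ring, closes by thermal disrotatory 6π-electrocyclisation of the (3E)-dienylketene between the ketene carbon and the diene terminus (bond C1'–C2'), and tautomerisation to the aromatic phenol makes the cascade irreversible. No stereocentre is created, and the racemic C4 of 20 becomes the sp2 carbon C1'. The selectivity needed is the orientation of the ketene–ynol ether (2+2) step, secured by the polarisation of the O–C≡C unit of 24 (nucleophilic at the allyl-bearing carbon) toward the electrophilic ketene carbonyl carbon, and chemoselectivity for the ynol ether over other ketene traps, secured because every hydroxyl of 20 is etherified and 24 is in excess.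

Step 11
Reactants: 29 benzannulation product (name as in step 10)
Product: 30 3-{[2,4,6-trihydroxy-3-(prop-2-en-1-yl)phenyl]methyl}-6-ethyl-4-hydroxy-5-methyl-2H-pyran-2-one
Conditions: TBAF (6 equiv), DMF, rt to 60 °C, argon; dilute HCl work-up
Reagents that add atoms: none
Why: Fluoride-induced desilylation cleaves the aryl silyl ether directly and fragments both 2-(trimethylsilyl)ethyl ethers by β-elimination to ethylene, fluorotrimethylsilane and the pyranone or phenol oxide, the allyl group and the lactone being inert to fluoride.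

Step 12
Reactants: 30 3-{[2,4,6-trihydroxy-3-(prop-2-en-1-yl)phenyl]methyl}-6-ethyl-4-hydroxy-5-methyl-2H-pyran-2-one
Product: 31 3-{[3-acetyl-2,4,6-trihydroxy-5-(prop-2-en-1-yl)phenyl]methyl}-6-ethyl-4-hydroxy-5-methyl-2H-pyran-2-one
Conditions: Ac2O (1.5 equiv), BF3·OEt2 (6 equiv), 1,4-dioxane, rt; then aq. NaOAc, MeOH, 40 °C
Reagents that add atoms: acetic anhydride, CC(=O)OC(C)=O
Why: Friedel–Crafts acylation can occur only at C5', the single unsubstituted carbon of the phloroglucinol, flanked by two hydroxyls; acetylation on oxygen is reversed by Fries shift under BF3 or by the methanolic acetate work-up, and a monosubstituted allyl alkene, unlike a prenyl group, should tolerate the Lewis acid.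

Step 13
Reactants: 31 3-{[3-acetyl-2,4,6-trihydroxy-5-(prop-2-en-1-yl)phenyl]methyl}-6-ethyl-4-hydroxy-5-methyl-2H-pyran-2-one; 32 2-methylbut-2-ene
Product: 33 arzanol, 3-{[3-acetyl-2,4,6-trihydroxy-5-(3-methylbut-2-en-1-yl)phenyl]methyl}-6-ethyl-4-hydroxy-5-methyl-2H-pyran-2-one
Conditions: second-generation Grubbs catalyst RuCl2(=CHPh)(H2IMes)(PCy3) (10 mol %), 2-methylbut-2-ene–CH2Cl2 (1:1), 40 °C, sealed tube
Reagents that add atoms: none
Why: Olefin cross-metathesis exchanges the methylene of the monosubstituted allyl alkene for the isopropylidene of 2-methylbut-2-ene used in large excess, a standard late-stage entry to prenyl arenes that tolerates free phenols, ketones and lactones, and the trisubstituted product has no E/Z element.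

**Compound list**

1 | pentan-3-one | CCC(=O)CC | starting material
2 | (Z)-trimethyl(pent-2-en-3-yloxy)silane | C/C=C(/CC)O[Si](C)(C)C | intermediate
3 | malonyl dichloride | O=C(Cl)CC(=O)Cl | starting material
4 | 6-ethyl-4-hydroxy-5-methyl-2H-pyran-2-one | CCc1oc(=O)cc(O)c1C | intermediate
5 | allyl methyl carbonate | C=CCOC(=O)OC | starting material
6 | 6-ethyl-4-hydroxy-5-methyl-3-(prop-2-en-1-yl)-2H-pyran-2-one | CCc1oc(=O)c(CC=C)c(O)c1C | intermediate
7 | 2-(trimethylsilyl)ethanol | C[Si](C)(C)CCO | starting material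
8 | 6-ethyl-5-methyl-3-(prop-2-en-1-yl)-4-[2-(trimethylsilyl)ethoxy]-2H-pyran-2-one | CCc1oc(=O)c(CC=C)c(OCC[Si](C)(C)C)c1C | intermediate
9 | 3-[3-(9-borabicyclo[3.3.1]nonan-9-yl)propyl]-6-ethyl-5-methyl-4-[2-(trimethylsilyl)ethoxy]-2H-pyran-2-one | CCc1oc(=O)c(CCCB2C3CCCC2CCC3)c(OCC[Si](C)(C)C)c1C | intermediate
10 | 6-ethyl-3-(3-hydroxypropyl)-5-methyl-4-[2-(trimethylsilyl)ethoxy]-2H-pyran-2-one | CCc1oc(=O)c(CCCO)c(OCC[Si](C)(C)C)c1C | intermediate
11 | 3-Pyr-propanal | CCc1oc(=O)c(CCC=O)c(OCC[Si](C)(C)C)c1C | intermediate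
12 | 3-Pyr-propanoic acid | CCc1oc(=O)c(CCC(=O)O)c(OCC[Si](C)(C)C)c1C | intermediate
13 | trichloroethylene | ClC=C(Cl)Cl | starting material
14 | potassium 2-(trimethylsilyl)ethoxide | [K+].[O-]CC[Si](C)(C)C | intermediate
15 | (E)-[2-(1,2-dichloroethenyloxy)ethyl]trimethylsilane | Cl/C=C(/Cl)OCC[Si](C)(C)C | intermediate
16 | lithium [2-(trimethylsilyl)ethoxy]ethynide | [Li]C#COCC[Si](C)(C)C | intermediate
17 | [2-(ethynyloxy)ethyl]trimethylsilane | C#COCC[Si](C)(C)C | intermediate
18 | 3-Pyr-propanoyl chloride | CCc1oc(=O)c(CCC(=O)Cl)c(OCC[Si](C)(C)C)c1C | intermediate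
19 | 3-Pyr-prop-1-en-1-one (ketene) | CCc1oc(=O)c(CC=C=O)c(OCC[Si](C)(C)C)c1C | intermediate
20 | racemic 4-(Pyr-methyl)-3-[2-(trimethylsilyl)ethoxy]cyclobut-2-en-1-one | O=C1C=C(OCC[Si](C)(C)C)C1Cc1c(OCC[Si](C)(C)C)c(C)c(CC)oc1=O | intermediate
21 | pent-1-en-4-yne | C=CCC#C | starting material
22 | lithium pent-4-en-1-yn-1-ide | [Li]C#CCC=C | intermediate
23 | lithium pent-4-en-1-yn-1-olate | [Li]OC#CCC=C | intermediate
24 | triisopropyl(pent-4-en-1-yn-1-yloxy)silane | C=CCC#CO[Si](C(C)C)(C(C)C)C(C)C | intermediate
25 | (3Z)-5-Pyr-3-[2-(trimethylsilyl)ethoxy]penta-1,3-dien-1-one (vinylketene) | O=C=C/C(OCC[Si](C)(C)C)=C/Cc1c(OCC[Si](C)(C)C)c(C)c(CC)oc1=O | intermediate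
26 | racemic 2-(prop-2-en-1-yl)-3-(triisopropylsilyloxy)-4-{(1Z)-3-Pyr-1-[2-(trimethylsilyl)ethoxy]prop-1-en-1-yl}cyclobut-2-en-1-one | O=C1C(CC=C)=C(O[Si](C(C)C)(C(C)C)C(C)C)C1/C(OCC[Si](C)(C)C)=C/Cc1c(OCC[Si](C)(C)C)c(C)c(CC)oc1=O | intermediate
27 | (3E,5Z)-2-(prop-2-en-1-yl)-7-Pyr-3-(triisopropylsilyloxy)-5-[2-(trimethylsilyl)ethoxy]hepta-1,3,5-trien-1-one (dienylketene) | O=C=C(CC=C)/C(O[Si](C(C)C)(C(C)C)C(C)C)=C\C(OCC[Si](C)(C)C)=C\Cc1c(OCC[Si](C)(C)C)c(C)c(CC)oc1=O | intermediate
28 | racemic 2-(prop-2-en-1-yl)-6-(Pyr-methyl)-3-(triisopropylsilyloxy)-5-[2-(trimethylsilyl)ethoxy]cyclohexa-2,4-dien-1-one | O=C1C(CC=C)=C(O[Si](C(C)C)(C(C)C)C(C)C)C=C(OCC[Si](C)(C)C)C1Cc1c(OCC[Si](C)(C)C)c(C)c(CC)oc1=O | intermediate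
29 | 3-{[2-hydroxy-3-(prop-2-en-1-yl)-4-(triisopropylsilyloxy)-6-[2-(trimethylsilyl)ethoxy]phenyl]methyl}-6-ethyl-5-methyl-4-[2-(trimethylsilyl)ethoxy]-2H-pyran-2-one | Oc1c(CC=C)c(O[Si](C(C)C)(C(C)C)C(C)C)cc(OCC[Si](C)(C)C)c1Cc1c(OCC[Si](C)(C)C)c(C)c(CC)oc1=O | intermediate
30 | 3-{[2,4,6-trihydroxy-3-(prop-2-en-1-yl)phenyl]methyl}-6-ethyl-4-hydroxy-5-methyl-2H-pyran-2-one | CCc1oc(=O)c(Cc2c(O)cc(O)c(CC=C)c2O)c(O)c1C | intermediate
31 | 3-{[3-acetyl-2,4,6-trihydroxy-5-(prop-2-en-1-yl)phenyl]methyl}-6-ethyl-4-hydroxy-5-methyl-2H-pyran-2-one | CCc1oc(=O)c(Cc2c(O)c(CC=C)c(O)c(C(C)=O)c2O)c(O)c1C | intermediate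
32 | 2-methylbut-2-ene | CC=C(C)C | starting material
33 | arzanol | CCc1oc(=O)c(Cc2c(O)c(CC=C(C)C)c(O)c(C(C)=O)c2O)c(O)c1C | target

**Step count and risks**

Total: 13 steps. Longest linear sequence: 11 steps (1–6, 8, 10–13) from pentan-3-one.

Most likely to fail, first: step 10. The vinylogous-ester cyclobutenone may open too slowly at temperatures the ynol ether survives. The phenol formed may then be acylated by the vinylketene, or the ynol ether may be consumed by self-reaction before the cycloaddition is complete. The fallback uses known chemistry and forms the CH2 bridge by Mannich base/methide alkylation instead of building the ring. It sets out from 4 and returns at 31. Pyranone 4 is aminomethylated with dimethylmethylideneammonium iodide in CH2Cl2 to 3-[(dimethylamino)methyl]-6-ethyl-4-hydroxy-5-methyl-2H-pyran-2-one F1. Purchased 2,4,6-trihydroxyacetophenone is C-allylated (allyl bromide, NaOMe, MeOH, 0 °C) to 1-[2,4,6-trihydroxy-3-(prop-2-en-1-yl)phenyl]ethan-1-one F2. Heating F1 with F2 in acetonitrile should expel dimethylamine to give 6-ethyl-5-methyl-3-methylidene-2H-pyran-2,4(3H)-dione F3, which is not isolated. The free ring carbon of F2 captures F3 to give 31, and step 13 follows unchanged.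

Second: step 8. Dimerisation of the aldoketene and amine-induced oligomerisation may outrun the cycloaddition, because the alkynyl ether cannot be used as solvent. The fallback releases the same ketene 19 slowly from a neutral precursor by Wolff rearrangement. It sets out from 8 and returns at 20. Alkene 8 is cleaved (OsO4 cat., NaIO4, 2,6-lutidine, dioxane–H2O; Lemieux–Johnson) to 2-Pyr-acetaldehyde F4. Pinnick oxidation (NaClO2, NaH2PO4, 2-methylbut-2-ene, t-BuOH–H2O) gives 2-Pyr-acetic acid F5. 1-Chloro-N,N,2-trimethylprop-1-en-1-amine gives 2-Pyr-acetyl chloride F6, and excess diazomethane gives 1-diazo-3-Pyr-propan-2-one F7. Treating F7 with AgO2CPh (10 mol %) and Et3N in THF containing 17 should expel nitrogen, the 1,2-shift delivers ketene 19, and its (2+2) cycloaddition with 17 gives 20.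

Third: step 12. Acetylation may stop on oxygen without migrating to carbon, and the Lewis acid may protonate the very electron-rich ring at C1' and cleave the diarylmethane bridge. The fallback replaces electrophilic acylation by cross-coupling on the protected ring. It sets out from 29 and returns at 31. Compound 29 is brominated para to its free hydroxyl (NBS, CH2Cl2, −78 °C) to the 5'-bromo derivative of 29 F8. Stille coupling with tributyl(1-ethoxyvinyl)stannane (Pd(PPh3)4, toluene, 100 °C) gives the 5'-(1-ethoxyvinyl) derivative of 29 F9. 1 M HCl in THF hydrolyses the enol ether to the 5'-acetyl derivative of 29 F10. TBAF under the conditions of step 11 then gives 31.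

**Further compounds**

F1 | step 10 | 3-[(dimethylamino)methyl]-6-ethyl-4-hydroxy-5-methyl-2H-pyran-2-one | CCc1oc(=O)c(CN(C)C)c(O)c1C
F2 | step 10 | 1-[2,4,6-trihydroxy-3-(prop-2-en-1-yl)phenyl]ethan-1-one | CC(=O)c1c(O)cc(O)c(CC=C)c1O
F3 | step 10 | 6-ethyl-5-methyl-3-methylidene-2H-pyran-2,4(3H)-dione | CCC1=C(C)C(=O)C(=C)C(=O)O1
F4 | step 8 | 2-Pyr-acetaldehyde | CCc1oc(=O)c(CC=O)c(OCC[Si](C)(C)C)c1C
F5 | step 8 | 2-Pyr-acetic acid | CCc1oc(=O)c(CC(=O)O)c(OCC[Si](C)(C)C)c1C
F6 | step 8 | 2-Pyr-acetyl chloride | CCc1oc(=O)c(CC(=O)Cl)c(OCC[Si](C)(C)C)c1C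
F7 | step 8 | 1-diazo-3-Pyr-propan-2-one | CCc1oc(=O)c(CC(=O)C=[N+]=[N-])c(OCC[Si](C)(C)C)c1C
F8 | step 12 | 5'-bromo derivative of 29 | Oc1c(CC=C)c(O[Si](C(C)C)(C(C)C)C(C)C)c(Br)c(OCC[Si](C)(C)C)c1Cc1c(OCC[Si](C)(C)C)c(C)c(CC)oc1=O
F9 | step 12 | 5'-(1-ethoxyvinyl) derivative of 29 | Oc1c(CC=C)c(O[Si](C(C)C)(C(C)C)C(C)C)c(C(=C)OCC)c(OCC[Si](C)(C)C)c1Cc1c(OCC[Si](C)(C)C)c(C)c(CC)oc1=O
F10 | step 12 | 5'-acetyl derivative of 29 | Oc1c(CC=C)c(O[Si](C(C)C)(C(C)C)C(C)C)c(C(C)=O)c(OCC[Si](C)(C)C)c1Cc1c(OCC[Si](C)(C)C)c(C)c(CC)oc1=O
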